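**Retrosynthetic overview**

1. Ring C is closed last, at the O1–C2 bond, by Mitsunobu displacement of an (R)-benzylic carbinol by the C8a phenol with inversion.
2. The strategy rests on ring A: a free hydroxyl on C6 para to the oxygen on C8a, methoxy groups on C5 and C7, and the carbonyl carbon C4 on C4a. This is the pattern left when a 2-silyloxyfuran/alkyne cycloadduct opens, so C5–C6 and C4a–C8a are disconnected to silyloxyfuran 9 and methoxy ynone 7.
3. Ynone 7 comes from β-keto ester 1 by Noyori hydrogenation (the only stereocenter), silylation, Weinreb amide formation and lithium methoxyacetylide addition; furan 9 comes from methyl tetronate.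
4. Order of rings: ring B is bought with 1, ring A is made in step 6, ring C in step 8.

Key step: step 6

Remark on the chemistry: C2 of the target is (S). O, aryl and CH2 keep their CIP ranking in the open-chain carbinol, so an (R)-carbinol closed with inversion is required. Flavanone numbering (C4a, C5 … C8a) is used for ring A throughout.

**Route**

Step 1
Reactants: 1 ethyl 3-(3,4-dimethoxyphenyl)-3-oxopropanoate
Product: 2 ethyl (3R)-3-(3,4-dimethoxyphenyl)-3-hydroxypropanoate
Conditions: RuCl2[(S)-BINAP] (0.5 mol%), H2 (50 atm), EtOH, 50 °C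
Reagents that add atoms: none
Why: Noyori asymmetric hydrogenation of a β-keto ester, in which the substrate chelates ruthenium through both carbonyl oxygens and (S)-BINAP directs hydride to the face that gives the (R)-carbinol (the same spatial sense that gives (S)-3-hydroxybutanoate from acetoacetate, the descriptor changing because aryl outranks CH2CO2Et).

Step 2
Reactants: 2 ethyl (3R)-3-(3,4-dimethoxyphenyl)-3-hydroxypropanoate
Product: 3 ethyl (3R)-3-[(tert-butyldimethylsilyl)oxy]-3-(3,4-dimethoxyphenyl)propanoate
Conditions: TBSCl, imidazole, DMF, rt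
Reagents that add atoms: tert-butyldimethylsilyl chloride, CC(C)(C)[Si](C)(C)Cl
Why: Standard silylation of a secondary alcohol, needed because a free β-hydroxy ynone would later cyclize to a dihydropyranone.

Step 3
Reactants: 3 ethyl (3R)-3-[(tert-butyldimethylsilyl)oxy]-3-(3,4-dimethoxyphenyl)propanoate
Product: 4 (3R)-3-[(tert-butyldimethylsilyl)oxy]-3-(3,4-dimethoxyphenyl)-N-methoxy-N-methylpropanamide
Conditions: MeNH(OMe)·HCl, i-PrMgCl, THF, −20 → 0 °C
Reagents that add atoms: N,O-dimethylhydroxylamine hydrochloride, CNOC.Cl
Why: Weinreb amide formation from an ester by the chloromagnesium amide made in the flask, which acylates at low temperature without β-elimination of the silyloxy group.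

Step 4
Reactants: 5 chloroacetaldehyde dimethyl acetal; 4 (3R)-3-[(tert-butyldimethylsilyl)oxy]-3-(3,4-dimethoxyphenyl)-N-methoxy-N-methylpropanamide
Product: 7 (5R)-5-[(tert-butyldimethylsilyl)oxy]-5-(3,4-dimethoxyphenyl)-1-methoxypent-1-yn-3-one, via lithium methoxyacetylide 6 (not isolated)
Conditions: 5, LiNEt2 (3 equiv, from Et2NH and n-BuLi), THF, 0 °C; then 4, −78 → −20 °C; inverse quench into cold pH 5 NaH2PO4 buffer/Et2O
Reagents that add atoms: none
Why: Double elimination (methanol, then HCl) from the acetal gives the lithium alkoxyacetylide, and its acyl substitution on the Weinreb amide stops at the chelated tetrahedral adduct, so the ynone is released only at the buffered quench.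

Step 5
Reactants: 8 4-methoxyfuran-2(5H)-one (methyl tetronate)
Product: 9 tert-butyl[(4-methoxyfuran-2-yl)oxy]dimethylsilane
Conditions: TBSOTf, Et3N, CH2Cl2, 0 °C → rt
Reagents that add atoms: tert-butyldimethylsilyl triflate, CC(C)(C)[Si](C)(C)OS(=O)(=O)C(F)(F)F
Why: Soft enolization of the butenolide (O-silylation of the carbonyl, then loss of a C5 proton) gives the aromatic 2-silyloxyfuran, the standard preparation of this diene class.

Step 6
Reactants: 9 tert-butyl[(4-methoxyfuran-2-yl)oxy]dimethylsilane; 7 (5R)-5-[(tert-butyldimethylsilyl)oxy]-5-(3,4-dimethoxyphenyl)-1-methoxypent-1-yn-3-one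
Product: 11 (3R)-3-[(tert-butyldimethylsilyl)oxy]-1-{6-[(tert-butyldimethylsilyl)oxy]-3-hydroxy-2,4-dimethoxyphenyl}-3-(3,4-dimethoxyphenyl)propan-1-one, via oxanorbornadiene cycloadduct 10 (not isolated)
Conditions: 9 (2 equiv), PhMe (1 M), 90–110 °C, sealed tube, Ar; then SiO2, CH2Cl2, rt
Reagents that add atoms: none
Why: Proposed new method: furan 9, a cyclic 1,3-dioxygenated diene, should add across the triple bond of 7 in a [4+2] cycloaddition that is concerted but highly asynchronous, or stepwise by Mukaiyama–Michael attack of furan C5 on the methoxy-bearing β-carbon followed by closure of the allenolate α-carbon onto the silyloxy-substituted furanium carbon; either way C5–C6 and C4a–C8a form and the six-membered carbocycle of ring A is closed by intermolecular cycloaddition as oxanorbornadiene 10. The closest known reaction type is the Diels–Alder benzannulation of 2-alkoxy- and 2-silyloxyfurans with acetylenic ketones and esters to 4-oxygenated phenols, and the untested element is a dienophile carrying an alkoxy donor on its β-carbon, which lowers its reactivity and is offset here by the doubly oxygenated furan and by heating (a methyl ynol ether cannot fragment by a retro-ene path). The oxygen bridge of 10 should then open at the silyloxy bridgehead, because only that heterolysis gives a cation stabilized by three oxygen substituents (on C8a, C7 and C5), and loss of the proton from C6 aromatizes ring A with the former furan oxygen as the free C6 hydroxyl and the silyl group still on O8a. No new stereocenter survives: the two bridgeheads of 10 arise as a mixture of facial diastereomers that converge on aromatization, and the silyl-protected (R)-carbinol is not touched under neutral thermal conditions. The regioselectivity needed, furan C5 to the β-carbon and furan C2 to the α-carbon, is secured by the match of the largest HOMO coefficient of the diene (C5, reinforced by the 4-methoxy group) with the largest LUMO coefficient of the ynone (the β-carbon).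

Step 7
Reactants: 11 (3R)-3-[(tert-butyldimethylsilyl)oxy]-1-{6-[(tert-butyldimethylsilyl)oxy]-3-hydroxy-2,4-dimethoxyphenyl}-3-(3,4-dimethoxyphenyl)propan-1-one
Product: 12 (3R)-1-(3,6-dihydroxy-2,4-dimethoxyphenyl)-3-(3,4-dimethoxyphenyl)-3-hydroxypropan-1-one
Conditions: HF·pyridine, pyridine, THF, 0 °C → rt, degassed, plastic vessel
Reagents that add atoms: none
Why: Fluoride cleavage of the aryl and the alkyl silyl ether under buffered conditions that form no enolate (no retro-aldol, no elimination to the chalcone) and keep the hydroquinone protonated, the stereocenter not being involved; any partly desilylated or silyl-migrated material from step 6 converges here.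

Step 8
Reactants: 12 (3R)-1-(3,6-dihydroxy-2,4-dimethoxyphenyl)-3-(3,4-dimethoxyphenyl)-3-hydroxypropan-1-one
Product: 13 (2S)-2-(3,4-dimethoxyphenyl)-6-hydroxy-5,7-dimethoxy-2,3-dihydro-4H-chromen-4-one
Conditions: PPh3, DIAD (slow addition), THF (0.02 M), 0 °C → rt
Reagents that add atoms: none
Why: Intramolecular Mitsunobu etherification in which the C8a phenol displaces the benzylic oxyphosphonium group through a six-membered 6-exo-tet transition state with inversion, turning the (R)-carbinol into (2S), while the C6 hydroxyl cannot cyclize (it would need a meta-bridged ring) and is shielded by two flanking methoxy groups.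

**Compound list**

1 | ethyl 3-(3,4-dimethoxyphenyl)-3-oxopropanoate | CCOC(=O)CC(=O)c1ccc(OC)c(OC)c1 | starting material
2 | ethyl (3R)-3-(3,4-dimethoxyphenyl)-3-hydroxypropanoate | CCOC(=O)C[C@@H](O)c1ccc(OC)c(OC)c1 | intermediate
3 | ethyl (3R)-3-[(tert-butyldimethylsilyl)oxy]-3-(3,4-dimethoxyphenyl)propanoate | CCOC(=O)C[C@@H](O[Si](C)(C)C(C)(C)C)c1ccc(OC)c(OC)c1 | intermediate
4 | (3R)-3-[(tert-butyldimethylsilyl)oxy]-3-(3,4-dimethoxyphenyl)-N-methoxy-N-methylpropanamide | CON(C)C(=O)C[C@@H](O[Si](C)(C)C(C)(C)C)c1ccc(OC)c(OC)c1 | intermediate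
5 | chloroacetaldehyde dimethyl acetal (2-chloro-1,1-dimethoxyethane) | COC(CCl)OC | starting material
6 | lithium methoxyacetylide (formed in the flask) | [Li]C#COC | intermediate
7 | (5R)-5-[(tert-butyldimethylsilyl)oxy]-5-(3,4-dimethoxyphenyl)-1-methoxypent-1-yn-3-one | COC#CC(=O)C[C@@H](O[Si](C)(C)C(C)(C)C)c1ccc(OC)c(OC)c1 | intermediate
8 | 4-methoxyfuran-2(5H)-one (methyl tetronate) | COC1=CC(=O)OC1 | starting material
9 | tert-butyl[(4-methoxyfuran-2-yl)oxy]dimethylsilane | COc1coc(O[Si](C)(C)C(C)(C)C)c1 | intermediate
10 | (3R)-3-[(tert-butyldimethylsilyl)oxy]-1-{1-[(tert-butyldimethylsilyl)oxy]-3,5-dimethoxy-7-oxabicyclo[2.2.1]hepta-2,5-dien-2-yl}-3-(3,4-dimethoxyphenyl)propan-1-one (both bridgehead diastereomers, formed in the flask) | COC1=CC2(O[Si](C)(C)C(C)(C)C)OC1C(OC)=C2C(=O)C[C@@H](O[Si](C)(C)C(C)(C)C)c1ccc(OC)c(OC)c1 | intermediate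
11 | (3R)-3-[(tert-butyldimethylsilyl)oxy]-1-{6-[(tert-butyldimethylsilyl)oxy]-3-hydroxy-2,4-dimethoxyphenyl}-3-(3,4-dimethoxyphenyl)propan-1-one | COc1cc(O[Si](C)(C)C(C)(C)C)c(C(=O)C[C@@H](O[Si](C)(C)C(C)(C)C)c2ccc(OC)c(OC)c2)c(OC)c1O | intermediate
12 | (3R)-1-(3,6-dihydroxy-2,4-dimethoxyphenyl)-3-(3,4-dimethoxyphenyl)-3-hydroxypropan-1-one | COc1cc(O)c(C(=O)C[C@@H](O)c2ccc(OC)c(OC)c2)c(OC)c1O | intermediate
13 | (2S)-2-(3,4-dimethoxyphenyl)-6-hydroxy-5,7-dimethoxy-2,3-dihydro-4H-chromen-4-one | COc1ccc([C@@H]2CC(=O)c3c(cc(OC)c(O)c3OC)O2)cc1OC | target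

**Step count**

Total: 8 steps. Longest linear sequence: 7 steps (steps 1–4, 6, 7, 8).

**Steps most likely to fail**

Step 6. The donor-substituted alkyne may react so slowly that the silyloxyfuran decomposes or is desilylated before cycloaddition. Alternatively, a zwitterion formed by Michael attack may collapse by silyl transfer to an open-chain butenolide instead of closing the second bond. The fallback uses known chemistry and builds ring A from a preformed arene. It sets out from Weinreb amide 4 and commercial 2,6-dimethoxybenzene-1,4-diol. Protection with MOMCl and i-Pr2NEt in CH2Cl2 would give the bis(methoxymethyl) ether F1. Directed ortho-lithiation with n-BuLi and TMEDA in THF at 0 °C, between a methoxy and a methoxymethoxy group (the two open positions are equivalent by symmetry), would give the aryllithium F2. Acylation of F2 with 4 at −78 °C would give the aryl ketone F3. Removal of both methoxymethyl groups with ZnBr2 and n-PrSH in CH2Cl2 at 0 °C would give the free hydroquinone F4, which still carries the carbinol silyl ether. Desilylation under the conditions of step 7 then comes back to the route at 12.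

Step 8. The electron-rich benzylic oxyphosphonium ion may ionize before displacement, or eliminate to the 2'-hydroxychalcone, which recloses without control; both erode the configuration at C2. The azodicarboxylate may also oxidize the hydroquinone. The fallback sets out from 12 and gives up the stereocenter on purpose. Dehydration with NaOAc in refluxing EtOH would give the 2'-hydroxychalcone F5, which should cyclize under the same conditions by oxa-Michael addition to the racemic flavanone F6. Kinetic resolution by asymmetric transfer hydrogenation (HCO2H/Et3N, with the enantiomer of Cp*RhCl(TsDPEN) that reduces the (2R)-ketone faster) would convert the unwanted enantiomer into the cis-flavan-4-ol F7. The unreduced (2S)-ketone is 13, where the fallback comes back to the route; at most half of the material is recovered this way.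

Step 4. Diethylamine and N,O-dimethylhydroxylamine are set free at the quench and may add in conjugate fashion to the very electrophilic alkoxy ynone. The ynol ether may also be hydrated to a β-keto ester during work-up or chromatography. The fallback sets out from Weinreb amide 4. Reduction with DIBAL-H in THF at −78 °C would give the aldehyde F8. Addition of lithium methoxyacetylide 6 at −78 °C would give the propargylic alcohol F9 as a mixture of C3 epimers; its alkoxide is no Michael acceptor and the amines are washed out at this stage. Neutral oxidation with activated MnO2 in CH2Cl2 (or Dess–Martin periodinane with NaHCO3) comes back to the route at 7.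

**Further compounds**

F1 | step 6 | 1,3-dimethoxy-2,5-bis(methoxymethoxy)benzene | COCOc1cc(OC)c(OCOC)c(OC)c1
F2 | step 6 | [2,4-dimethoxy-3,6-bis(methoxymethoxy)phenyl]lithium | [Li]c1c(OC)c(OCOC)c(OC)cc1OCOC
F3 | step 6 | (3R)-3-[(tert-butyldimethylsilyl)oxy]-1-[2,4-dimethoxy-3,6-bis(methoxymethoxy)phenyl]-3-(3,4-dimethoxyphenyl)propan-1-one | COCOc1cc(OC)c(OCOC)c(OC)c1C(=O)C[C@@H](O[Si](C)(C)C(C)(C)C)c1ccc(OC)c(OC)c1
F4 | step 6 | (3R)-3-[(tert-butyldimethylsilyl)oxy]-1-(3,6-dihydroxy-2,4-dimethoxyphenyl)-3-(3,4-dimethoxyphenyl)propan-1-one | COc1cc(O)c(C(=O)C[C@@H](O[Si](C)(C)C(C)(C)C)c2ccc(OC)c(OC)c2)c(OC)c1O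
F5 | step 8 | (2E)-1-(3,6-dihydroxy-2,4-dimethoxyphenyl)-3-(3,4-dimethoxyphenyl)prop-2-en-1-one | COc1cc(O)c(C(=O)/C=C/c2ccc(OC)c(OC)c2)c(OC)c1O
F6 | step 8 | rac-2-(3,4-dimethoxyphenyl)-6-hydroxy-5,7-dimethoxy-2,3-dihydro-4H-chromen-4-one | COc1ccc(C2CC(=O)c3c(cc(OC)c(O)c3OC)O2)cc1OC
F7 | step 8 | (2R,4R)-2-(3,4-dimethoxyphenyl)-5,7-dimethoxy-3,4-dihydro-2H-chromene-4,6-diol | COc1ccc([C@H]2C[C@@H](O)c3c(cc(OC)c(O)c3OC)O2)cc1OC
F8 | step 4 | (3R)-3-[(tert-butyldimethylsilyl)oxy]-3-(3,4-dimethoxyphenyl)propanal | O=CC[C@@H](O[Si](C)(C)C(C)(C)C)c1ccc(OC)c(OC)c1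
F9 | step 4 | (5R)-5-[(tert-butyldimethylsilyl)oxy]-5-(3,4-dimethoxyphenyl)-1-methoxypent-1-yn-3-ol (both C3 epimers) | COC#CC(O)C[C@@H](O[Si](C)(C)C(C)(C)C)c1ccc(OC)c(OC)c1
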